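**Retrosynthetic overview**
1. Numbering used below (labdane type): ring A = C1–C5 + C10 (gem-dimethyl on C4); ring B = C5–C10 (methyl on C8, side chain on C9, angular methyl on C10); side chain C11–C18 (methyl on C13, stereocentre C17, acid C18).
2. The C18 acid comes from primary alcohol 22; the (13E,15E)-diene comes from syn-carboalumination of alkyne 14 and Pd coupling with (E)-vinyl iodide 19, made from the (S)-Roche ester (source of C17).
3. Alkyne 14 comes from bicyclic dienone 9 by hydrogenation of C5=C6 (sets C5), removal of the C7 oxygen and one-carbon homologation at C13.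
4. Dienone 9 comes from ketone 6 (ring A, bought) and allenyl ketone 5 in one pot: an enantioselective Michael addition forms C9–C10, an aldol condensation forms C5–C6 and closes ring B. Ring order: A (pre-formed), then B.
5. Enabling feature: C10 is the only enolisable carbon next to a C5 carbonyl (C4 is quaternary), and the unit C6–C7–C8(CH3)=C9(CH2) of ring B is the skeleton of a 3-methyl-1,2-allenyl methyl ketone, whose sp carbon becomes C9 and whose acetyl CH3 becomes C6.

Key step: step 2

Remark 1: allene 5 (axis) and ketone 6 (C–H stereocentre) are used as racemates, because both stereo-elements are erased in step 2.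
Remark 2: the sense of induction of the chiral acid on this enol is assumed, not known; (R)-TRIP [(R)-3,3'-bis(2,4,6-triisopropylphenyl)-1,1'-binaphthyl-2,2'-diyl hydrogen phosphate] is written, and its enantiomer is the one to use if it proves to give (4aS)-9.
Remark 3: ylide 2 is taken as a catalogue Wittig reagent.

**Route**

Step 1
Reactants: 1 4-(benzyloxy)butanoic acid; 2 3-(triphenyl-λ5-phosphanylidene)butan-2-one
Product: 5 7-(benzyloxy)-3-methylhepta-3,4-dien-2-one (racemic), via 4-(benzyloxy)butanoyl chloride 3 (not isolated), via ketene 4 (not isolated)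
Conditions: (COCl)2, DMF (cat.), CH2Cl2, 0 °C to rt; concentrate; then 2, Et3N, CH2Cl2, 0 °C to rt
Reagents that add atoms: none
Why: Et3N dehydrochlorinates acid chloride 3 to ketene 4, whose C=O is olefinated by the acyl-stabilised ylide to give the 1,2-allenyl ketone (Wittig reaction of a ketene).

Step 2
Reactants: 5 7-(benzyloxy)-3-methylhepta-3,4-dien-2-one; 6 2,2,6-trimethylcyclohexan-1-one (racemic)
Product: 9 (4aR)-4-[3-(benzyloxy)propyl]-3,4a,8,8-tetramethyl-5,6,7,8-tetrahydronaphthalen-2(4aH)-one, via Michael adduct 7 (not isolated), via ketol 8 (not isolated)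
Conditions: 6 (3 equiv), (R)-TRIP (10 mol%), toluene, 50 °C; then powdered KOH, reflux, Dean–Stark trap
Reagents that add atoms: none
Why: Proposed new method: the chiral phosphoric acid should turn 6 into its only possible enol (C4 is quaternary, so enolisation can go only toward C10) and, while hydrogen-bonding the s-cis allenyl ketone, deliver the enol carbon C10 to the sp-hybridised central allene carbon, which forms the C9–C10 bond at a sterically open site and leaves the tetrasubstituted C8=C9 bond of the target in place once the dienol tautomerises to 7. The closest known reactions are the phosphoric-acid enol-catalysed Michael addition of α-branched cyclic ketones to vinyl ketones and the Michael addition of carbonyl pronucleophiles to the central carbon of 1,2-allenyl ketones, and the second stage is an ordinary Robinson-type aldol condensation under KOH with azeotropic removal of water. Ring B is closed by a 6-(enolendo)-exo-trig aldol addition of the methyl ketone enolate (C6) to the C5 carbonyl to give ketol 8, followed by E1cB loss of water to the cross-conjugated dienone. The only new stereocentre, quaternary C10, is set in the C–C bond-forming Michael event by the chiral phosphate, which shields one face of the planar enol. The step needs attack at the central allene carbon and the acetyl group cis to C10 for closure; the first is secured by conjugation with the ketone, the second by base-mediated E/Z equilibration of 7 through its dienolate. The ring ketone of 7 has no α-hydrogen and C6 is the only enolisable carbon that can reach C5 through a six-membered ring, so no other aldol mode competes.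

Step 3
Reactants: 9 (4aR)-4-[3-(benzyloxy)propyl]-3,4a,8,8-tetramethyl-5,6,7,8-tetrahydronaphthalen-2(4aH)-one
Product: 10 (4aS,8aS)-4-(3-hydroxypropyl)-3,4a,8,8-tetramethyl-4a,5,6,7,8,8a-hexahydronaphthalen-2(1H)-one
Conditions: H2 (1 atm), 10% Pd/C, EtOAc, rt
Reagents that add atoms: none
Why: Heterogeneous hydrogenation should saturate the trisubstituted C5=C6 bond in preference to the tetrasubstituted C8=C9 bond and cleave the benzyl ether (hydrogenolysis); hydrogen reaches C5 from the face opposite the syn-axial C10 and C4 methyl groups, which sets the trans ring fusion (5S).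

Step 4
Reactants: 10 (4aS,8aS)-4-(3-hydroxypropyl)-3,4a,8,8-tetramethyl-4a,5,6,7,8,8a-hexahydronaphthalen-2(1H)-one
Product: 12 3-[(4aS,8aS)-2,5,5,8a-tetramethyl-3,4,4a,5,6,7,8,8a-octahydronaphthalen-1-yl]propan-1-ol, via allylic diol 11 (not isolated)
Conditions: LiAlH4, Et2O, 0 °C; then AlCl3, reflux
Reagents that add atoms: none
Why: Mixed-hydride (chloroalane) hydrogenolysis of an α,β-unsaturated ketone: 1,2-reduction gives the allylic alkoxide of 11, AlCl3 ionises it, and the allyl cation takes hydride at the unhindered secondary C7, which keeps the tetrasubstituted C8=C9 bond.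

Step 5
Reactants: 12 3-[(4aS,8aS)-2,5,5,8a-tetramethyl-3,4,4a,5,6,7,8,8a-octahydronaphthalen-1-yl]propan-1-ol
Product: 13 3-[(4aS,8aS)-2,5,5,8a-tetramethyl-3,4,4a,5,6,7,8,8a-octahydronaphthalen-1-yl]propanal
Conditions: Dess–Martin periodinane, CH2Cl2, 0 °C to rt
Reagents that add atoms: none
Why: Dess–Martin oxidation of a primary alcohol stops at the aldehyde and leaves the hindered tetrasubstituted alkene untouched.

Step 6
Reactants: 13 3-[(4aS,8aS)-2,5,5,8a-tetramethyl-3,4,4a,5,6,7,8,8a-octahydronaphthalen-1-yl]propanal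
Product: 14 (4aS,8aS)-5-(but-3-yn-1-yl)-1,1,4a,6-tetramethyl-1,2,3,4,4a,7,8,8a-octahydronaphthalene
Conditions: dimethyl (1-diazo-2-oxopropyl)phosphonate, K2CO3, MeOH, 0 °C to rt
Reagents that add atoms: dimethyl (1-diazo-2-oxopropyl)phosphonate, CC(=O)C(=[N+]=[N-])P(=O)(OC)OC
Why: Seyferth–Gilbert homologation with the Ohira–Bestmann reagent converts the aldehyde into the terminal alkyne (C13≡C14) under mild base; no stereocentre is α to the aldehyde.

Step 7
Reactants: 15 methyl (2S)-3-hydroxy-2-methylpropanoate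
Product: 16 methyl (2S)-3-[(tert-butyldimethylsilyl)oxy]-2-methylpropanoate
Conditions: t-BuMe2SiCl, imidazole, DMF, rt
Reagents that add atoms: tert-butyldimethylsilyl chloride, CC(C)(C)[Si](C)(C)Cl
Why: Standard silylation of a primary alcohol; the stereocentre is not involved.

Step 8
Reactants: 16 methyl (2S)-3-[(tert-butyldimethylsilyl)oxy]-2-methylpropanoate
Product: 18 (2S)-3-[(tert-butyldimethylsilyl)oxy]-2-methylpropanal, via aluminium hemiacetal 17 (not isolated)
Conditions: i-Bu2AlH (1.05 equiv), CH2Cl2, −78 °C; cold aqueous work-up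
Reagents that add atoms: none
Why: Partial reduction of the ester stops at the tetrahedral aluminium hemiacetal 17 at −78 °C, which releases the aldehyde on work-up; the α-stereocentre is kept if 18 is used at once without chromatography.

Step 9
Reactants: 18 (2S)-3-[(tert-butyldimethylsilyl)oxy]-2-methylpropanal
Product: 19 tert-butyl{[(2R,3E)-4-iodo-2-methylbut-3-en-1-yl]oxy}dimethylsilane
Conditions: CrCl2, CHI3, THF, 0 °C to rt
Reagents that add atoms: iodoform, IC(I)I
Why: Takai olefination: the gem-dichromium reagent from CHI3 adds to the aldehyde and eliminates to the (E)-vinyl iodide under non-basic conditions that do not epimerise the α-centre (the descriptor changes from S to R only through the priority switch).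

Step 10
Reactants: 14 (4aS,8aS)-5-(but-3-yn-1-yl)-1,1,4a,6-tetramethyl-1,2,3,4,4a,7,8,8a-octahydronaphthalene; 19 tert-butyl{[(2R,3E)-4-iodo-2-methylbut-3-en-1-yl]oxy}dimethylsilane
Product: 21 tert-butyl({(2R,3E,5E)-2,6-dimethyl-8-[(4aS,8aS)-2,5,5,8a-tetramethyl-3,4,4a,5,6,7,8,8a-octahydronaphthalen-1-yl]octa-3,5-dien-1-yl}oxy)dimethylsilane, via alkenylalane 20 (not isolated)
Conditions: Me3Al, Cp2ZrCl2 (25 mol%), CH2Cl2, 0 °C to rt; then 19, Pd(PPh3)4 (5 mol%), ZnCl2 (cat.), THF, rt
Reagents that add atoms: trimethylaluminium, C[Al](C)C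
Why: Zirconium-catalysed carboalumination adds CH3 and Al syn across the terminal alkyne with Al at the terminus (sets 13E), and the alkenylalane couples with the (E)-iodide with retention at both partners (Negishi coupling), which gives the (13E,15E)-diene.

Step 11
Reactants: 21 tert-butyl({(2R,3E,5E)-2,6-dimethyl-8-[(4aS,8aS)-2,5,5,8a-tetramethyl-3,4,4a,5,6,7,8,8a-octahydronaphthalen-1-yl]octa-3,5-dien-1-yl}oxy)dimethylsilane
Product: 22 (2R,3E,5E)-2,6-dimethyl-8-[(4aS,8aS)-2,5,5,8a-tetramethyl-3,4,4a,5,6,7,8,8a-octahydronaphthalen-1-yl]octa-3,5-dien-1-ol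
Conditions: Bu4NF, THF, 0 °C to rt
Reagents that add atoms: none
Why: Fluoride-mediated cleavage of the primary silyl ether; nothing else in the molecule is fluoride-labile.

Step 12
Reactants: 22 (2R,3E,5E)-2,6-dimethyl-8-[(4aS,8aS)-2,5,5,8a-tetramethyl-3,4,4a,5,6,7,8,8a-octahydronaphthalen-1-yl]octa-3,5-dien-1-ol
Product: 24 (2R,3E,5E)-2,6-dimethyl-8-[(4aS,8aS)-2,5,5,8a-tetramethyl-3,4,4a,5,6,7,8,8a-octahydronaphthalen-1-yl]octa-3,5-dienoic acid, via dienal 23 (not isolated)
Conditions: TEMPO (20 mol%), PhI(OAc)2, MeCN/aqueous pH 7 buffer, 0 °C to rt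
Reagents that add atoms: water, O
Why: Oxoammonium (TEMPO/PhI(OAc)2) oxidation takes the primary alcohol through aldehyde 23 and its hydrate to the acid at near-neutral pH, which should avoid enolisation of C17 and migration of the β,γ-double bond into conjugation.

**Compound list**
1 | 4-(benzyloxy)butanoic acid | OC(=O)CCCOCc1ccccc1 | starting material
2 | 3-(triphenyl-λ5-phosphanylidene)butan-2-one | CC(=O)C(C)=P(c1ccccc1)(c1ccccc1)c1ccccc1 | starting material
3 | 4-(benzyloxy)butanoyl chloride | ClC(=O)CCCOCc1ccccc1 | intermediate (not isolated)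
4 | 4-(benzyloxy)but-1-en-1-one (ketene) | O=C=CCCOCc1ccccc1 | intermediate (not isolated)
5 | 7-(benzyloxy)-3-methylhepta-3,4-dien-2-one (racemic) | CC(=O)C(C)=C=CCCOCc1ccccc1 | intermediate
6 | 2,2,6-trimethylcyclohexan-1-one (racemic) | CC1CCCC(C)(C)C1=O | starting material
7 | (2R)-2-{1-[3-(benzyloxy)propyl]-2-methyl-3-oxobut-1-en-1-yl}-2,6,6-trimethylcyclohexan-1-one (E/Z mixture) | CC(=O)C(C)=C(CCCOCc1ccccc1)[C@@]2(C)CCCC(C)(C)C2=O | intermediate (not isolated)
8 | (4aR)-4-[3-(benzyloxy)propyl]-8a-hydroxy-3,4a,8,8-tetramethyl-4a,5,6,7,8,8a-hexahydronaphthalen-2(1H)-one (C8a not assigned) | CC1=C(CCCOCc2ccccc2)[C@@]3(C)CCCC(C)(C)C3(O)CC1=O | intermediate (not isolated)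
9 | (4aR)-4-[3-(benzyloxy)propyl]-3,4a,8,8-tetramethyl-5,6,7,8-tetrahydronaphthalen-2(4aH)-one | CC1=C(CCCOCc2ccccc2)[C@@]3(C)CCCC(C)(C)C3=CC1=O | intermediate
10 | (4aS,8aS)-4-(3-hydroxypropyl)-3,4a,8,8-tetramethyl-4a,5,6,7,8,8a-hexahydronaphthalen-2(1H)-one | CC1=C(CCCO)[C@@]2(C)CCCC(C)(C)[C@@H]2CC1=O | intermediate
11 | (4aS,8aS)-4-(3-hydroxypropyl)-3,4a,8,8-tetramethyl-1,2,4a,5,6,7,8,8a-octahydronaphthalen-2-ol (C2 epimers, held as aluminium alkoxide) | CC1=C(CCCO)[C@@]2(C)CCCC(C)(C)[C@@H]2CC1O | intermediate (not isolated)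
12 | 3-[(4aS,8aS)-2,5,5,8a-tetramethyl-3,4,4a,5,6,7,8,8a-octahydronaphthalen-1-yl]propan-1-ol | CC1=C(CCCO)[C@@]2(C)CCCC(C)(C)[C@@H]2CC1 | intermediate
13 | 3-[(4aS,8aS)-2,5,5,8a-tetramethyl-3,4,4a,5,6,7,8,8a-octahydronaphthalen-1-yl]propanal | CC1=C(CCC=O)[C@@]2(C)CCCC(C)(C)[C@@H]2CC1 | intermediate
14 | (4aS,8aS)-5-(but-3-yn-1-yl)-1,1,4a,6-tetramethyl-1,2,3,4,4a,7,8,8a-octahydronaphthalene | CC1=C(CCC#C)[C@@]2(C)CCCC(C)(C)[C@@H]2CC1 | intermediate
15 | methyl (2S)-3-hydroxy-2-methylpropanoate | COC(=O)[C@@H](C)CO | starting material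
16 | methyl (2S)-3-[(tert-butyldimethylsilyl)oxy]-2-methylpropanoate | COC(=O)[C@@H](C)CO[Si](C)(C)C(C)(C)C | intermediate
17 | diisobutylaluminium hemiacetal of 16 | COC(O[Al](CC(C)C)CC(C)C)[C@@H](C)CO[Si](C)(C)C(C)(C)C | intermediate (not isolated)
18 | (2S)-3-[(tert-butyldimethylsilyl)oxy]-2-methylpropanal | O=C[C@@H](C)CO[Si](C)(C)C(C)(C)C | intermediate
19 | tert-butyl{[(2R,3E)-4-iodo-2-methylbut-3-en-1-yl]oxy}dimethylsilane | I/C=C/[C@@H](C)CO[Si](C)(C)C(C)(C)C | intermediate
20 | dimethyl{(1E)-2-methyl-4-[(4aS,8aS)-2,5,5,8a-tetramethyl-3,4,4a,5,6,7,8,8a-octahydronaphthalen-1-yl]but-1-en-1-yl}alumane | CC1=C(CC/C(C)=C/[Al](C)C)[C@@]2(C)CCCC(C)(C)[C@@H]2CC1 | intermediate (not isolated)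
21 | tert-butyl({(2R,3E,5E)-2,6-dimethyl-8-[(4aS,8aS)-2,5,5,8a-tetramethyl-3,4,4a,5,6,7,8,8a-octahydronaphthalen-1-yl]octa-3,5-dien-1-yl}oxy)dimethylsilane | CC1=C(CC/C(C)=C/C=C/[C@@H](C)CO[Si](C)(C)C(C)(C)C)[C@@]2(C)CCCC(C)(C)[C@@H]2CC1 | intermediate
22 | (2R,3E,5E)-2,6-dimethyl-8-[(4aS,8aS)-2,5,5,8a-tetramethyl-3,4,4a,5,6,7,8,8a-octahydronaphthalen-1-yl]octa-3,5-dien-1-ol | CC1=C(CC/C(C)=C/C=C/[C@@H](C)CO)[C@@]2(C)CCCC(C)(C)[C@@H]2CC1 | intermediate
23 | (2R,3E,5E)-2,6-dimethyl-8-[(4aS,8aS)-2,5,5,8a-tetramethyl-3,4,4a,5,6,7,8,8a-octahydronaphthalen-1-yl]octa-3,5-dienal | CC1=C(CC/C(C)=C/C=C/[C@@H](C)C=O)[C@@]2(C)CCCC(C)(C)[C@@H]2CC1 | intermediate (not isolated)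
24 | (2R,3E,5E)-2,6-dimethyl-8-[(4aS,8aS)-2,5,5,8a-tetramethyl-3,4,4a,5,6,7,8,8a-octahydronaphthalen-1-yl]octa-3,5-dienoic acid | CC1=C(CC/C(C)=C/C=C/[C@@H](C)C(=O)O)[C@@]2(C)CCCC(C)(C)[C@@H]2CC1 | target

**Step count**
Total: 12 steps. Longest linear sequence: 9 steps (steps 1–6, 10, 11, 12, from acid 1).

**Steps most likely to fail**

Step 2 (Proposed new method). What may go wrong: under the acid, allenyl ketone 5 may be consumed by isomerisation to a conjugated dienone or by cycloisomerisation to a furan before the hindered enol of 6 adds to it, or the addition may go with weak facial discrimination. The fallback uses known reaction types only, sets out from ketone 6 and comes back at dienone 9; it brings in the C9 substituent after the annulation instead of with the acceptor. Chiral-phosphoric-acid enol-catalysed Michael addition of 6 to but-3-en-2-one should give (2R)-2,6,6-trimethyl-2-(3-oxobutyl)cyclohexan-1-one F1. KOH with azeotropic removal of water closes it to (4aR)-4a,8,8-trimethyl-4,4a,5,6,7,8-hexahydronaphthalen-2(3H)-one F2 (Robinson annulation). LiN(i-Pr)2 then MeI methylates the kinetic enolate to (4aR)-3,4a,8,8-tetramethyl-4,4a,5,6,7,8-hexahydronaphthalen-2(3H)-one F3. DDQ dehydrogenates F3 to the cross-conjugated (4aR)-3,4a,8,8-tetramethyl-5,6,7,8-tetrahydronaphthalen-2(4aH)-one F4. Conjugate addition of [3-(benzyloxy)propyl]magnesium bromide F5 (from benzyl 3-bromopropyl ether and Mg) under CuBr·SMe2 catalysis should occur at the only β-carbon that carries a hydrogen and give (4aR)-4-[3-(benzyloxy)propyl]-3,4a,8,8-tetramethyl-4,4a,5,6,7,8-hexahydronaphthalen-2(3H)-one F6. A second DDQ dehydrogenation, which can only go across C8–C9 because both γ-positions are quaternary, returns 9.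

Step 4. What may go wrong: the allyl cation may partition the wrong way, taking hydride at C9 (transposed C7=C8 alkene) or losing a proton to give ring dienes. The fallback sets out from enone 10 and comes back at alcohol 12 without a cation: ethane-1,2-dithiol with BF3·OEt2 should give the 1,3-dithiolane of 10 F7, and desulfurisation with Raney Ni (deactivated, EtOH, reflux) removes the sulfur to give 12.

Step 3. What may go wrong: hydrogen may be delivered to the methyl-bearing face of C5 (cis-fused product), or uptake at the hindered C5=C6 bond may be so slow that the C8=C9 bond starts to be reduced. The fallback sets out from dienone 9 and comes back at 10 by electron transfer instead of surface hydrogenation: Li in NH3/THF with one equivalent of t-BuOH at −78 °C should reduce the less substituted enone half and cleave the benzyl ether, giving the dilithium dienolate-alkoxide F8, in which C5 has been protonated axially (trans fusion). Quenching excess Li with isoprene and then adding NH4Cl protonates F8 at C6 and gives 10.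

**Further compounds**
F1 | step 2 | (2R)-2,6,6-trimethyl-2-(3-oxobutyl)cyclohexan-1-one | CC(=O)CC[C@@]1(C)CCCC(C)(C)C1=O
F2 | step 2 | (4aR)-4a,8,8-trimethyl-4,4a,5,6,7,8-hexahydronaphthalen-2(3H)-one | O=C1CC[C@@]2(C)CCCC(C)(C)C2=C1
F3 | step 2 | (4aR)-3,4a,8,8-tetramethyl-4,4a,5,6,7,8-hexahydronaphthalen-2(3H)-one (C3 epimers) | CC1C[C@@]2(C)CCCC(C)(C)C2=CC1=O
F4 | step 2 | (4aR)-3,4a,8,8-tetramethyl-5,6,7,8-tetrahydronaphthalen-2(4aH)-one | CC1=C[C@@]2(C)CCCC(C)(C)C2=CC1=O
F5 | step 2 | [3-(benzyloxy)propyl]magnesium bromide | Br[Mg]CCCOCc1ccccc1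
F6 | step 2 | (4aR)-4-[3-(benzyloxy)propyl]-3,4a,8,8-tetramethyl-4,4a,5,6,7,8-hexahydronaphthalen-2(3H)-one (C3 and C4 epimers) | CC1C(CCCOCc3ccccc3)[C@@]2(C)CCCC(C)(C)C2=CC1=O
F7 | step 4 | 1,3-dithiolane (ethane-1,2-diyl dithioketal) of 10 | CC1=C(CCCO)[C@@]2(C)CCCC(C)(C)[C@@H]2CC13SCCS3
F8 | step 3 | dilithium dienolate-alkoxide from 9 | [Li+].[Li+].CC1=C(CCC[O-])[C@@]2(C)CCCC(C)(C)[C@@H]2C=C1[O-]
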